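## Retrosynthetic overview

1. The target comes from global desilylation of a tris-silylated trans-lactone; C3 is set last by base equilibration, because the 3,4-trans lactone is the thermodynamic isomer.
2. The C3–CH2–aryl unit comes from a rhodium-catalysed 1,4-addition of an arylboronic acid to an α-methylene-γ-butyrolactone.
3. The key C4–C7' bond and both C4 and C7' stereocentres come from an iridium-catalysed, anti-selective, enantioselective reductive allylation of O-silyl vanillin with racemic 4-acetoxy-3-methylenebutyrolactone.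
4. The lactone donor comes from the Baylis–Hillman adduct of methyl acrylate and glycolaldehyde, then lactonisation (the only ring closure, done before any coupling) and acetylation.
5. Both aryl partners come from guaiacol, made from catechol: hydroxyalkylation/oxidative decarboxylation gives the aldehyde; bromination, silylation and borylation give the boronic acid.

Numbering used below: lactone O1, C2 (C=O), C3 (α), C4 (β), C5 (OCH2); C7' is the carbinol carbon on C4. The target is (3R,4R,7'S), with C4/C7' anti and C3/C4 trans.

Assumption: (S)-SEGPHOS is taken to give the 7'S carbinol, as in the related iridium-catalysed anti-crotylations; if the sense proved opposite, (R)-SEGPHOS would be used with nothing else changed.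

## Route

Step 1
Reactants: 1 catechol
Product: 2 guaiacol (2-methoxyphenol)
Conditions: MeI (1.0 equiv), K2CO3 (1.0 equiv), acetone, reflux; NaOH extraction to remove veratrole
Reagents that add atoms: iodomethane CI
Why: Williamson O-methylation of the catecholate with one equivalent of MeI favours the monoether, which is separated from neutral veratrole and water-soluble catechol by extraction; no stereocentre.

Step 2
Reactants: 2 guaiacol
Product: 5 vanillin, via 4-hydroxy-3-methoxymandelic acid 3 (not isolated), via 4-hydroxy-3-methoxyphenylglyoxylic acid 4 (not isolated)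
Conditions: OHCCO2H (50% aq), NaOH, H2O, 30 °C; then CuSO4 (10 mol%), air, 95 °C; then H2SO4 to pH 3, 60 °C
Reagents that add atoms: glyoxylic acid O=CC(=O)O
Why: Electrophilic hydroxyalkylation of the phenoxide by glyoxylate goes para to the phenoxide oxygen (the industrial vanillin sequence), copper-catalysed aerobic oxidation gives the aryl glyoxylate, and acid-induced decarboxylation releases the aldehyde; the mandelic stereocentre is destroyed.

Step 3
Reactants: 5 vanillin
Product: 6 3-methoxy-4-(triisopropylsilyloxy)benzaldehyde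
Conditions: TIPSCl (1.2 equiv), imidazole (2.5 equiv), DMF, rt
Reagents that add atoms: chlorotriisopropylsilane CC(C)[Si](Cl)(C(C)C)C(C)C
Why: Imidazole-promoted silylation of the phenol; the bulky TIPS ether is chosen because it survives the phosphate base, the aqueous [Rh(cod)OH]2 medium and DBU in later steps.

Step 4
Reactants: 2 guaiacol
Product: 7 4-bromo-2-methoxyphenol
Conditions: NBS (1.0 equiv), MeCN, 0 °C
Reagents that add atoms: N-bromosuccinimide O=C1CCC(=O)N1Br
Why: Electrophilic aromatic bromination goes para to the free hydroxyl, the stronger donor, so the 1,2,4-pattern of the second aryl unit is fixed.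

Step 5
Reactants: 7 4-bromo-2-methoxyphenol
Product: 8 (4-bromo-2-methoxyphenoxy)triisopropylsilane
Conditions: TIPSCl (1.2 equiv), imidazole (2.5 equiv), DMF, rt
Reagents that add atoms: chlorotriisopropylsilane CC(C)[Si](Cl)(C(C)C)C(C)C
Why: Phenol silylation as in step 3, needed before organolithium formation.

Step 6
Reactants: 8 (4-bromo-2-methoxyphenoxy)triisopropylsilane
Product: 11 [3-methoxy-4-(triisopropylsilyloxy)phenyl]boronic acid, via aryllithium 9 (not isolated), via lithium aryltrimethoxyborate 10 (not isolated)
Conditions: n-BuLi (1.05 equiv), THF, −78 °C; B(OMe)3 (1.5 equiv), −78 °C to rt; 1 M HCl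
Reagents that add atoms: trimethyl borate COB(OC)OC; water O
Why: Bromine–lithium exchange, borylation of the aryllithium with trimethyl borate and hydrolysis of the ate complex give the boronic acid.

Step 7
Reactants: 12 methyl acrylate; 13 glycolaldehyde dimer (2,5-dihydroxy-1,4-dioxane)
Product: 15 methyl 3,4-dihydroxy-2-methylenebutanoate (racemic), via glycolaldehyde 14 (not isolated)
Conditions: 13 (1.0 equiv, i.e. 2 equiv of monomer), DABCO (0.5 equiv), 1,4-dioxane/H2O (1:1), rt, 48 h; silica gel chromatography
Reagents that add atoms: none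
Why: Morita–Baylis–Hillman reaction, in which the dimer opens in water to two molecules of monomeric glycolaldehyde, one of which is taken up by the DABCO–acrylate zwitterion while the other remains as the excess that drives the slow addition and is removed on purification; the racemic carbinol is acceptable because this centre is erased at the π-allyl stage in step 10.

Step 8
Reactants: 15 methyl 3,4-dihydroxy-2-methylenebutanoate
Product: 16 4-hydroxy-3-methylenedihydrofuran-2(3H)-one (racemic)
Conditions: TsOH·H2O (5 mol%), CH2Cl2, rt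
Reagents that add atoms: none
Why: Acid-catalysed lactonisation by the primary hydroxyl closes the five-membered ring (the secondary hydroxyl could only give a β-lactone).

Step 9
Reactants: 16 4-hydroxy-3-methylenedihydrofuran-2(3H)-one
Product: 17 4-acetoxy-3-methylenedihydrofuran-2(3H)-one (racemic)
Conditions: Ac2O (1.5 equiv), pyridine (2.0 equiv), CH2Cl2, 0 °C
Reagents that add atoms: acetic anhydride CC(=O)OC(C)=O
Why: O-acylation of the secondary allylic alcohol; any allylic transposition to the primary acetate is harmless, since both regioisomers ionise to the same π-allyl.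

Step 10
Reactants: 6 3-methoxy-4-(triisopropylsilyloxy)benzaldehyde; 17 4-acetoxy-3-methylenedihydrofuran-2(3H)-one
Product: 18 (R)-4-[(S)-hydroxy(3-methoxy-4-triisopropylsilyloxyphenyl)methyl]-3-methylenedihydrofuran-2(3H)-one
Conditions: 17 (1.5 equiv), [Ir(cod)Cl]2 (2.5 mol%), (S)-SEGPHOS (5 mol%), 4-cyano-3-nitrobenzoic acid (10 mol%), K3PO4 (1.0 equiv), i-PrOH (2.0 equiv), THF, 60 °C
Reagents that add atoms: none
Why: Proposed new method: iridium-catalysed transfer-hydrogenative carbonyl allylation with a lactone-embedded Baylis–Hillman acetate as allyl donor, in which the ortho-cyclometalated iridium C,O-benzoate (returned to its monovalent state by 2-propanol) ionises either enantiomer of 17 to one π-allyl, the σ-allyl with iridium on the exocyclic CH2 is ring-locked in the E-like geometry (C5 trans to CH2–Ir) so that addition to the aldehyde through the closed chair transition state can only give the C4/C7' anti product, and (S)-SEGPHOS selects the aldehyde face that gives 4R,7'S; the closest known reaction types are the iridium-catalysed 2-(alkoxycarbonyl)allylation with acyclic acrylate-derived allyl donors and the anti-selective crotylation with α-methylallyl acetate.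

Step 11
Reactants: 18 (R)-4-[(S)-hydroxy(3-methoxy-4-triisopropylsilyloxyphenyl)methyl]-3-methylenedihydrofuran-2(3H)-one
Product: 19 (R)-4-[(S)-(tert-butyldimethylsilyloxy)(3-methoxy-4-triisopropylsilyloxyphenyl)methyl]-3-methylenedihydrofuran-2(3H)-one
Conditions: TBSOTf (1.3 equiv), 2,6-lutidine (2.0 equiv), CH2Cl2, −78 to 0 °C
Reagents that add atoms: tert-butyldimethylsilyl triflate CC(C)(C)[Si](C)(C)OS(=O)(=O)C(F)(F)F
Why: Silylation of the secondary benzylic alcohol blocks translactonisation onto the C7' oxygen during the basic steps that follow; no stereocentre is touched.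

Step 12
Reactants: 19 (R)-4-[(S)-(tert-butyldimethylsilyloxy)(3-methoxy-4-triisopropylsilyloxyphenyl)methyl]-3-methylenedihydrofuran-2(3H)-one; 11 [3-methoxy-4-(triisopropylsilyloxy)phenyl]boronic acid
Product: 20 (4R)-4-[(S)-(tert-butyldimethylsilyloxy)(3-methoxy-4-triisopropylsilyloxyphenyl)methyl]-3-(3-methoxy-4-triisopropylsilyloxybenzyl)dihydrofuran-2(3H)-one as a mixture of C3 epimers
Conditions: [Rh(cod)OH]2 (2.5 mol%), 11 (2.0 equiv), 1,4-dioxane/H2O (10:1), 40 °C
Reagents that add atoms: none
Why: Hayashi–Miyaura conjugate addition, in which the aryl–rhodium adds to the unhindered exocyclic methylene and water protonates the oxa-π-allylrhodium; protonation at C3 is not controlled (a cis-enriched mixture is expected) and is corrected in step 13, while C4 and C7' are untouched.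

Step 13
Reactants: 20 C3-epimer mixture from step 12
Product: 21 (3R,4R)-4-[(S)-(tert-butyldimethylsilyloxy)(3-methoxy-4-triisopropylsilyloxyphenyl)methyl]-3-(3-methoxy-4-triisopropylsilyloxybenzyl)dihydrofuran-2(3H)-one
Conditions: DBU (1.0 equiv), dry PhMe, 80 °C, 12 h
Reagents that add atoms: none
Why: Thermodynamic epimerisation, in which reversible deprotonation at C3 (the only acidic C–H) equilibrates the lactone to the more stable 3,4-trans isomer and so sets C3 as R; the minor cis epimer is separated and recycled.

Step 14
Reactants: 21 (3R,4R)-tris-silyl lactone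
Product: 22 (3R,4R)-4-[(S)-hydroxy(4-hydroxy-3-methoxyphenyl)methyl]-3-(4-hydroxy-3-methoxybenzyl)dihydrofuran-2(3H)-one
Conditions: TBAF (4.0 equiv), AcOH (4.0 equiv), THF, 0 °C to rt
Reagents that add atoms: none
Why: Fluoride-mediated cleavage of the two aryl TIPS ethers and the benzylic TBS ether; the acetic acid buffer avoids both free phenoxide (quinone methide formation and C7' epimerisation) and strong acid (ionisation of the p-hydroxybenzylic alcohol), so all three stereocentres are retained.

## Compound list

1 | catechol | Oc1ccccc1O | starting material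
2 | guaiacol (2-methoxyphenol) | COc1ccccc1O | intermediate
3 | 4-hydroxy-3-methoxymandelic acid (racemic) | COc1cc(C(O)C(=O)O)ccc1O | intermediate
4 | 4-hydroxy-3-methoxyphenylglyoxylic acid | COc1cc(C(=O)C(=O)O)ccc1O | intermediate
5 | vanillin (4-hydroxy-3-methoxybenzaldehyde) | COc1cc(C=O)ccc1O | intermediate
6 | 3-methoxy-4-(triisopropylsilyloxy)benzaldehyde | COc1cc(C=O)ccc1O[Si](C(C)C)(C(C)C)C(C)C | intermediate
7 | 4-bromo-2-methoxyphenol | COc1cc(Br)ccc1O | intermediate
8 | (4-bromo-2-methoxyphenoxy)triisopropylsilane | COc1cc(Br)ccc1O[Si](C(C)C)(C(C)C)C(C)C | intermediate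
9 | [3-methoxy-4-(triisopropylsilyloxy)phenyl]lithium | [Li]c1ccc(O[Si](C(C)C)(C(C)C)C(C)C)c(OC)c1 | intermediate
10 | lithium trimethoxy[3-methoxy-4-(triisopropylsilyloxy)phenyl]borate | [Li+].CO[B-](OC)(OC)c1ccc(O[Si](C(C)C)(C(C)C)C(C)C)c(OC)c1 | intermediate
11 | [3-methoxy-4-(triisopropylsilyloxy)phenyl]boronic acid | COc1cc(B(O)O)ccc1O[Si](C(C)C)(C(C)C)C(C)C | intermediate
12 | methyl acrylate | C=CC(=O)OC | starting material
13 | glycolaldehyde dimer (2,5-dihydroxy-1,4-dioxane) | OC1COC(O)CO1 | starting material
14 | glycolaldehyde | O=CCO | intermediate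
15 | methyl 3,4-dihydroxy-2-methylenebutanoate (racemic) | C=C(C(O)CO)C(=O)OC | intermediate
16 | 4-hydroxy-3-methylenedihydrofuran-2(3H)-one (racemic) | C=C1C(O)COC1=O | intermediate
17 | 4-acetoxy-3-methylenedihydrofuran-2(3H)-one (racemic) | CC(=O)OC1COC(=O)C1=C | intermediate
18 | (R)-4-[(S)-hydroxy(3-methoxy-4-triisopropylsilyloxyphenyl)methyl]-3-methylenedihydrofuran-2(3H)-one | C=C1C(=O)OC[C@@H]1[C@H](O)c1ccc(O[Si](C(C)C)(C(C)C)C(C)C)c(OC)c1 | intermediate
19 | (R)-4-[(S)-(tert-butyldimethylsilyloxy)(3-methoxy-4-triisopropylsilyloxyphenyl)methyl]-3-methylenedihydrofuran-2(3H)-one | C=C1C(=O)OC[C@@H]1[C@H](O[Si](C)(C)C(C)(C)C)c1ccc(O[Si](C(C)C)(C(C)C)C(C)C)c(OC)c1 | intermediate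
20 | (4R)-4-[(S)-(tert-butyldimethylsilyloxy)(3-methoxy-4-triisopropylsilyloxyphenyl)methyl]-3-(3-methoxy-4-triisopropylsilyloxybenzyl)dihydrofuran-2(3H)-one, mixture of C3 epimers | COc1cc(CC2C(=O)OC[C@@H]2[C@H](O[Si](C)(C)C(C)(C)C)c2ccc(O[Si](C(C)C)(C(C)C)C(C)C)c(OC)c2)ccc1O[Si](C(C)C)(C(C)C)C(C)C | intermediate
21 | (3R,4R)-4-[(S)-(tert-butyldimethylsilyloxy)(3-methoxy-4-triisopropylsilyloxyphenyl)methyl]-3-(3-methoxy-4-triisopropylsilyloxybenzyl)dihydrofuran-2(3H)-one | COc1cc(C[C@H]2C(=O)OC[C@@H]2[C@H](O[Si](C)(C)C(C)(C)C)c2ccc(O[Si](C(C)C)(C(C)C)C(C)C)c(OC)c2)ccc1O[Si](C(C)C)(C(C)C)C(C)C | intermediate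
22 | (3R,4R)-4-[(S)-hydroxy(4-hydroxy-3-methoxyphenyl)methyl]-3-(4-hydroxy-3-methoxybenzyl)dihydrofuran-2(3H)-one | COc1cc(C[C@H]2C(=O)OC[C@@H]2[C@H](O)c2ccc(O)c(OC)c2)ccc1O | target

## Step count and risks

Total step count: 14.
Longest linear sequence: 8 steps (1, 2, 3, 10, 11, 12, 13, 14 from catechol; equally 7, 8, 9, 10, 11, 12, 13, 14 from methyl acrylate and glycolaldehyde dimer). The boronic acid branch is 7 steps (1, 4, 5, 6, 12, 13, 14).

The three steps most likely to fail:

Step 10 (the proposed new iridium coupling). The electron-poor donor 17 may suffer conjugate reduction or O-allylation, and the product alkoxide may translactonise onto C7' under the basic conditions. The fallback uses known chemistry and sets out from alcohol 16 and aldehyde 6. PBr3 in Et2O at 0 °C converts 16, with allylic transposition, into 3-(bromomethyl)furan-2(5H)-one F1. F1 and 6 are then joined by a catalytic asymmetric Nozaki–Hiyama–Kishi 2-(alkoxycarbonyl)allylation (CrCl2 10 mol%, a chiral carbazole bis(oxazoline) ligand, Mn powder and TMSCl in stoichiometric amounts, THF). The allylchromium reacts through the same ring-locked E-allyl chair and gives the anti adduct as (R)-4-[(S)-(3-methoxy-4-triisopropylsilyloxyphenyl)(trimethylsilyloxy)methyl]-3-methylenedihydrofuran-2(3H)-one F2. Brief treatment with dilute aqueous HCl in THF removes the trimethylsilyl group, and the route is rejoined at 18.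

Step 13 (setting C3 by equilibration, together with the uncontrolled protonation in step 12). The trans:cis ratio at equilibrium may be too low, or hot DBU may erode the aryl silyl ethers. The fallback sets C3 kinetically and sets out from 18 and bromide 8. A Heck reaction (Pd(OAc)2, P(o-tol)3, Et3N, DMF, 90 °C) gives (R,E)-4-[(S)-hydroxy(3-methoxy-4-triisopropylsilyloxyphenyl)methyl]-3-(3-methoxy-4-triisopropylsilyloxybenzylidene)dihydrofuran-2(3H)-one F3. Hydroxyl-directed hydrogenation with [Ir(cod)(PCy3)(py)]PF6 under H2 (1 atm) in CH2Cl2 delivers hydrogen to C3 from the face of the carbinol-bearing substituent and gives (3R,4R)-4-[(S)-hydroxy(3-methoxy-4-triisopropylsilyloxyphenyl)methyl]-3-(3-methoxy-4-triisopropylsilyloxybenzyl)dihydrofuran-2(3H)-one F4. The conditions of step 14 then remove the two silyl groups, and the route is rejoined at 22.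

Step 2 (one-pot hydroxyalkylation and oxidative decarboxylation). On laboratory scale, ortho attack, double hydroxyalkylation and over-oxidation can lower the yield of vanillin. The fallback sets out from bromide 8, which the route already makes. n-BuLi in THF at −78 °C gives aryllithium 9, DMF adds to give lithium (dimethylamino)[3-methoxy-4-(triisopropylsilyloxy)phenyl]methanolate F5, and aqueous NH4Cl releases the aldehyde. The route is rejoined at 6, bypassing 3, 4 and 5.

## Further compounds

F1 | step 10 | 3-(bromomethyl)furan-2(5H)-one | O=C1OCC=C1CBr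
F2 | step 10 | (R)-4-[(S)-(3-methoxy-4-triisopropylsilyloxyphenyl)(trimethylsilyloxy)methyl]-3-methylenedihydrofuran-2(3H)-one | C=C1C(=O)OC[C@@H]1[C@H](O[Si](C)(C)C)c1ccc(O[Si](C(C)C)(C(C)C)C(C)C)c(OC)c1
F3 | step 13 | (R,E)-4-[(S)-hydroxy(3-methoxy-4-triisopropylsilyloxyphenyl)methyl]-3-(3-methoxy-4-triisopropylsilyloxybenzylidene)dihydrofuran-2(3H)-one | COc1cc(/C=C2/C(=O)OC[C@@H]2[C@H](O)c2ccc(O[Si](C(C)C)(C(C)C)C(C)C)c(OC)c2)ccc1O[Si](C(C)C)(C(C)C)C(C)C
F4 | step 13 | (3R,4R)-4-[(S)-hydroxy(3-methoxy-4-triisopropylsilyloxyphenyl)methyl]-3-(3-methoxy-4-triisopropylsilyloxybenzyl)dihydrofuran-2(3H)-one | COc1cc(C[C@H]2C(=O)OC[C@@H]2[C@H](O)c2ccc(O[Si](C(C)C)(C(C)C)C(C)C)c(OC)c2)ccc1O[Si](C(C)C)(C(C)C)C(C)C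
F5 | step 2 | lithium (dimethylamino)[3-methoxy-4-(triisopropylsilyloxy)phenyl]methanolate | [Li+].CN(C)C([O-])c1ccc(O[Si](C(C)C)(C(C)C)C(C)C)c(OC)c1
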